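**Plan**

- Cuts: the aryl ether bond between C8 of the genistein A ring and the 4'-oxygen of the chlorodaidzein B ring; then, in each half, the pyranone ring (C4–C4a acyl bond, C2, O1–C2). This leads back to 2-chlororesorcinol, 4-hydroxyphenylacetic acid (used twice), DMF (C2, twice) and a six-carbon unit for the genistein A ring.
- Enabling feature: C8 of the genistein A ring lies between C7–O and C8a–O1, so it is C2 of a resorcinol, the α-carbon of a masked 1,3-dicarbonyl. As the o-quinone diazide (2-diazoniophenolate) this normally nucleophilic carbon becomes an electrophilic Rh carbenoid and can be joined to the equally nucleophilic 4'-oxygen (polarity reversal).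
- Forward order: the chlorodaidzein pyranone first (Cl fixed at C8 by the symmetry of 2-chlororesorcinol). Carbenoid O–H insertion then makes the hindered, di-ortho-oxygenated ether and at the same time frees the single OH that becomes O1. The genistein pyranone is annulated onto that OH, so only the 8-aryloxy isomer can form. Global O-demethylation ends the route.
- Stereochemistry: the target has no stereogenic element; nothing has to be set.

Key step: step 5

Remark: the target is achiral, so the request for a single enantiomer needs no action; dienone 10 has one sp3 centre but is racemic and transient.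
Remark: 1,3,5-trimethoxy-2-nitrobenzene, 2-chlororesorcinol and 4-hydroxyphenylacetic acid are taken as commercially available.

**Step 1**
Reactants: 1 1,3,5-trimethoxy-2-nitrobenzene
Product: 2 3,5-dimethoxy-2-nitrophenol
Conditions: BCl3 (1.1 equiv), CH2Cl2, −78 → 0 °C; aq. work-up
Reagents that add atoms: none
Why: Chelation-directed Lewis-acid ether cleavage: BCl3 held by a nitro oxygen should cleave only an ortho OMe (the two are equivalent, the para one is out of reach), and the chelated aryloxyborane formed resists a second cleavage.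

**Step 2**
Reactants: 2 3,5-dimethoxy-2-nitrophenol
Product: 4 6-diazo-3,5-dimethoxycyclohexa-2,4-dien-1-one, via 2-amino-3,5-dimethoxyphenol 3 (not isolated)
Conditions: H2 (1 atm), 10% Pd/C, EtOH, rt; filter under Ar; then AcOH (co-solvent), t-BuONO (1.2 equiv), 0 °C, dark; aq. NaHCO3 wash
Reagents that add atoms: tert-butyl nitrite, CC(C)(C)ON=O
Why: Catalytic nitro hydrogenation followed by diazotisation of an o-aminophenol, whose diazonium ion loses the phenolic proton to give the neutral o-quinone diazide; the air-sensitive aminophenol is carried on without isolation.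

**Step 3**
Reactants: 5 2-chlororesorcinol; 6 4-hydroxyphenylacetic acid
Product: 8 8-chloro-7-hydroxy-3-(4-hydroxyphenyl)-4H-chromen-4-one (8-chlorodaidzein), via deoxybenzoin 7 (not isolated)
Conditions: BF3·OEt2 (neat), 85 °C; then DMF, MsCl, 70 °C; aq. NaOAc
Reagents that add atoms: N,N-dimethylformamide, CN(C)C=O
Why: One-pot Friedel–Crafts acylation and Vilsmeier-type C-formylation/cyclisation (deoxybenzoin isoflavone synthesis): the two activated positions of symmetric 5 (C4/C6) are equivalent, so chlorine can only end at C8, and DMF supplies C2.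

**Step 4**
Reactants: 8 8-chlorodaidzein
Product: 9 8-chloro-3-(4-hydroxyphenyl)-7-methoxy-4H-chromen-4-one
Conditions: K2CO3 (1.0 equiv), MeI (1.05 equiv), DMF, 0 °C → rt
Reagents that add atoms: iodomethane, CI
Why: Williamson O-alkylation under acidity control: the 7-OH is a vinylogous carboxylic acid made more acidic by the ortho chlorine, so one equivalent of base should ionise and methylate it in preference to the 4'-OH.

**Step 5**
Reactants: 9 8-chloro-3-(4-hydroxyphenyl)-7-methoxy-4H-chromen-4-one; 4 6-diazo-3,5-dimethoxycyclohexa-2,4-dien-1-one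
Product: 11 2-[4-(8-chloro-7-methoxy-4-oxo-4H-chromen-3-yl)phenoxy]-3,5-dimethoxyphenol, via cyclohexadienone tautomer 10 (not isolated)
Conditions: Rh2(esp)2 (2 mol %), ClCH2CH2Cl, 70 °C, 4 (1.3 equiv) added over 4 h, Ar, dark
Reagents that add atoms: none
Why: Proposed new method: Rh2(esp)2 should extrude N2 from the 2-diazoniophenolate 4 to give an electrophilic α-oxo rhodium carbenoid at the ring carbon between C=O and C–OMe, the 4'-OH oxygen of 9 attacks it to give an oxonium ylide, and a 1,2-proton shift gives dienone 10, which enolises at once to the aromatic phenol 11. The closest known reaction types are the Rh(II)-catalysed O–H insertion of diazonaphthoquinones and cyclic 2-diazo-1,3-diones into alcohols and of acceptor diazocarbonyl compounds into phenols; what is new is their use on a simple benzo-o-quinone diazide to make a di-ortho-oxygenated diaryl ether. No ring is closed, and the only stereocentre formed (C6 of 10, racemic) is erased by the tautomerisation. The step needs chemoselectivity for O–H insertion over Wolff ring contraction, carbene dimerisation and attack on the C2=C3 enol ether or the arene C–H bonds of 9; thermal Rh catalysis in the dark, slow addition of 4, the para-substituted B ring of 9 and the methyl cap on its acidic 7-OH are meant to secure it. Site selectivity is built into 4: the carbenoid carbon is the only diazo carbon, so the ether can only form between the oxygen that becomes O1 and the one that becomes 7-O, and the OH of 11, flanked by the new aryloxy group, should be slow to insert a second time.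

**Step 6**
Reactants: 11 2-[4-(8-chloro-7-methoxy-4-oxo-4H-chromen-3-yl)phenoxy]-3,5-dimethoxyphenol; 6 4-hydroxyphenylacetic acid
Product: 13 8-[4-(8-chloro-7-methoxy-4-oxo-4H-chromen-3-yl)phenoxy]-3-(4-hydroxyphenyl)-5,7-dimethoxy-4H-chromen-4-one, via deoxybenzoin 12 (not isolated)
Conditions: BF3·OEt2, 80 °C; then DMF, MsCl, 70 °C; aq. NaOAc
Reagents that add atoms: N,N-dimethylformamide, CN(C)C=O
Why: The same one-pot deoxybenzoin isoflavone synthesis: BF3-mediated acylation should go ortho to the free OH (as with 3,5-dimethoxyphenol) and not between the two OMe groups, and since that OH is the only hydroxyl ortho to the new ketone, ring closure can only give the 8-aryloxy isomer.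

**Step 7**
Reactants: 13 8-[4-(8-chloro-7-methoxy-4-oxo-4H-chromen-3-yl)phenoxy]-3-(4-hydroxyphenyl)-5,7-dimethoxy-4H-chromen-4-one
Product: 14 Bisoflavolin H
Conditions: BBr3 (10 equiv), CH2Cl2, −78 °C → rt; MeOH quench, aq. work-up
Reagents that add atoms: none
Why: Lewis-acid cleavage of the three aryl methyl ethers (the 5-OMe helped by chelation to C4=O); the diaryl ether, the aryl chloride and both chromones offer no sp3 C–O bond and should survive.

**Compound list**

1 | 1,3,5-trimethoxy-2-nitrobenzene | COc1cc(OC)c([N+](=O)[O-])c(OC)c1 | starting material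
2 | 3,5-dimethoxy-2-nitrophenol | COc1cc(O)c([N+](=O)[O-])c(OC)c1 | intermediate
3 | 2-amino-3,5-dimethoxyphenol | COc1cc(O)c(N)c(OC)c1 | intermediate
4 | 6-diazo-3,5-dimethoxycyclohexa-2,4-dien-1-one | COC1=CC(=O)C(=[N+]=[N-])C(OC)=C1 | intermediate
5 | 2-chlororesorcinol | Oc1cccc(O)c1Cl | starting material
6 | 4-hydroxyphenylacetic acid | OC(=O)Cc1ccc(O)cc1 | starting material
7 | 1-(3-chloro-2,4-dihydroxyphenyl)-2-(4-hydroxyphenyl)ethan-1-one | O=C(Cc1ccc(O)cc1)c1ccc(O)c(Cl)c1O | intermediate
8 | 8-chloro-7-hydroxy-3-(4-hydroxyphenyl)-4H-chromen-4-one (8-chlorodaidzein) | O=c1c(-c2ccc(O)cc2)coc2c(Cl)c(O)ccc12 | intermediate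
9 | 8-chloro-3-(4-hydroxyphenyl)-7-methoxy-4H-chromen-4-one | COc1ccc2c(=O)c(-c3ccc(O)cc3)coc2c1Cl | intermediate
10 | 6-[4-(8-chloro-7-methoxy-4-oxo-4H-chromen-3-yl)phenoxy]-3,5-dimethoxycyclohexa-2,4-dien-1-one (racemic) | COC1=CC(=O)C(Oc2ccc(-c3coc4c(Cl)c(OC)ccc4c3=O)cc2)C(OC)=C1 | intermediate
11 | 2-[4-(8-chloro-7-methoxy-4-oxo-4H-chromen-3-yl)phenoxy]-3,5-dimethoxyphenol | COc1cc(O)c(Oc2ccc(-c3coc4c(Cl)c(OC)ccc4c3=O)cc2)c(OC)c1 | intermediate
12 | 1-{3-[4-(8-chloro-7-methoxy-4-oxo-4H-chromen-3-yl)phenoxy]-2-hydroxy-4,6-dimethoxyphenyl}-2-(4-hydroxyphenyl)ethan-1-one | COc1cc(OC)c(Oc2ccc(-c3coc4c(Cl)c(OC)ccc4c3=O)cc2)c(O)c1C(=O)Cc1ccc(O)cc1 | intermediate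
13 | 8-[4-(8-chloro-7-methoxy-4-oxo-4H-chromen-3-yl)phenoxy]-3-(4-hydroxyphenyl)-5,7-dimethoxy-4H-chromen-4-one | COc1cc(OC)c(Oc2ccc(-c3coc4c(Cl)c(OC)ccc4c3=O)cc2)c2occ(-c3ccc(O)cc3)c(=O)c12 | intermediate
14 | Bisoflavolin H | O=c1c(-c2ccc(Oc3c(O)cc(O)c4c(=O)c(-c5ccc(O)cc5)coc34)cc2)coc2c(Cl)c(O)ccc12 | target

Total step count: 7
Longest linear sequence: 5 steps (steps 1, 2, 5, 6, 7 or steps 3, 4, 5, 6, 7)

**Steps most likely to fail**

1. Step 5 (proposed new method). The diazoniophenolate, stabilised by two methoxy donors, may be slow to give the carbenoid; the carbene may then dimerise, ring-contract on heating, or react at the chromone enol ether faster than it inserts into the O–H bond. The fallback uses known chemistry, sets out from 9 and comes back at 14. Phenol 9 is O-arylated with commercial 2-iodo-1,3,5-trimethoxybenzene in an Ullmann coupling (CuI, picolinic acid, K3PO4, DMSO, 90 °C) to give 8-chloro-7-methoxy-3-[4-(2,4,6-trimethoxyphenoxy)phenyl]-4H-chromen-4-one F1. Friedel–Crafts acylation with 4-methoxyphenylacetyl chloride and AlCl3 (CH2Cl2, 0 °C → rt) should acylate the trimethoxy ring and cleave the methoxy group squeezed between the new ketone and the aryloxy group, as 1,2,3,5-tetramethoxybenzene gives 2-hydroxy-3,4,6-trimethoxyaryl ketones, to give deoxybenzoin F2. DMF-DMA (toluene, 95 °C) closes the pyranone to the tetramethyl ether F3, and BBr3 as in step 7 gives 14.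

2. Step 6. Acylation at the crowded ring may be slow, BF3 may cleave the methoxy group ortho to the ketone before ring closure (which would open the way to the 6-aryloxy isomer), or the Vilsmeier closure may stay incomplete. The fallback sets out from 11 and comes back at 13, and makes the C3–aryl bond by cross-coupling instead of carrying the aryl group in with the acyl unit. Ortho-acetylation of 11 (AcOH, BF3·OEt2, 60 °C, as in the preparation of 2-hydroxy-4,6-dimethoxyacetophenone) gives acetophenone F4. DMF-DMA (95 °C) gives enaminone F5. Iodine (CHCl3/MeOH, rt) cyclises it to 3-iodochromone F6. Suzuki coupling with 4-hydroxyphenylboronic acid (Pd(PPh3)4, K2CO3, dioxane/H2O, 80 °C; the aryl chloride should stay untouched) gives 13.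

3. Step 4. Discrimination between the two phenols may be poor, with methylation also at the 4'-oxygen and double methylation. The fallback sets out from 5 and comes back at 9, and takes the differentiation from the building block. Symmetric 5 is mono-O-methylated (Me2SO4 0.9 equiv, K2CO3, acetone; statistical, separable) to 2-chloro-3-methoxyphenol F7. The one-pot sequence of step 3 with 6 (BF3·OEt2, 85 °C; then DMF, MsCl) acylates ortho to the free OH to give deoxybenzoin F8, which is not isolated and closes to 9.

**Further compounds**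

F1 | step 5 | 8-chloro-7-methoxy-3-[4-(2,4,6-trimethoxyphenoxy)phenyl]-4H-chromen-4-one | COc1cc(OC)c(Oc2ccc(-c3coc4c(Cl)c(OC)ccc4c3=O)cc2)c(OC)c1
F2 | step 5 | 1-{3-[4-(8-chloro-7-methoxy-4-oxo-4H-chromen-3-yl)phenoxy]-2-hydroxy-4,6-dimethoxyphenyl}-2-(4-methoxyphenyl)ethan-1-one | COc1ccc(CC(=O)c2c(OC)cc(OC)c(Oc3ccc(-c4coc5c(Cl)c(OC)ccc5c4=O)cc3)c2O)cc1
F3 | step 5 | 8-[4-(8-chloro-7-methoxy-4-oxo-4H-chromen-3-yl)phenoxy]-5,7-dimethoxy-3-(4-methoxyphenyl)-4H-chromen-4-one | COc1ccc(-c2coc3c(Oc4ccc(-c5coc6c(Cl)c(OC)ccc6c5=O)cc4)c(OC)cc(OC)c3c2=O)cc1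
F4 | step 6 | 1-{3-[4-(8-chloro-7-methoxy-4-oxo-4H-chromen-3-yl)phenoxy]-2-hydroxy-4,6-dimethoxyphenyl}ethan-1-one | COc1cc(OC)c(Oc2ccc(-c3coc4c(Cl)c(OC)ccc4c3=O)cc2)c(O)c1C(C)=O
F5 | step 6 | (E)-1-{3-[4-(8-chloro-7-methoxy-4-oxo-4H-chromen-3-yl)phenoxy]-2-hydroxy-4,6-dimethoxyphenyl}-3-(dimethylamino)prop-2-en-1-one | COc1cc(OC)c(Oc2ccc(-c3coc4c(Cl)c(OC)ccc4c3=O)cc2)c(O)c1C(=O)/C=C/N(C)C
F6 | step 6 | 8-[4-(8-chloro-7-methoxy-4-oxo-4H-chromen-3-yl)phenoxy]-3-iodo-5,7-dimethoxy-4H-chromen-4-one | COc1cc(OC)c(Oc2ccc(-c3coc4c(Cl)c(OC)ccc4c3=O)cc2)c2occ(I)c(=O)c12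
F7 | step 4 | 2-chloro-3-methoxyphenol | COc1cccc(O)c1Cl
F8 | step 4 | 1-(3-chloro-2-hydroxy-4-methoxyphenyl)-2-(4-hydroxyphenyl)ethan-1-one | COc1ccc(C(=O)Cc2ccc(O)cc2)c(O)c1Cl
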